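**Plan**
- Cuts: the benzene ring of the benzofuran is opened at C7'–C7a' (electrocyclisation, then aromatisation), then at C4'=C5' (Knoevenagel) and C3a'–C4' (formylation), leaving a 2,4-disubstituted furan. The pentane chain (C2 = carbinol carbon, C4 = methine on the heteroarene) is cut at C2–C3 (lithiation–borylation).
- Enabling feature: the ring C3a'/C4'/C5'/C6'/C7'/C7a' bears acetyl on C5' beside hydroxyl on C6'. That is one pentane-2,4-dione unit (a carbonyl carbon = C6', the central carbon = C5', a methyl carbon = C7') bonded to an aldehyde carbon (C4') on the furan.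
- Forward order: the chromene and furan rings are bought. A furylpropyl boronic ester and a chromenylethyl carbamate are joined at C2–C3, the furan is formylated, condensed with the dione and enol-silylated, the benzene ring closes last, then both silyl groups are removed.
- Stereochemistry: C4 (S) comes from a copper-catalysed enantioselective protoboration of the isopropenylfuran. C2 (R) comes from the (S)-carbamate (Noyori hydrogenation) through stereospecific lithiation–borylation–oxidation. Neither centre is touched afterwards.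

Key step: step 15

Remark: the antipode of DTBM-SEGPHOS used in step 4 is taken to be the one that delivers the S boronic ester (both antipodes are sold); its sense is to be fixed in a pilot run by correlation.

**Step 1**
Reactants: 1 4-bromofuran-2-carbaldehyde
Product: 2 rac-1-(4-bromofuran-2-yl)ethan-1-ol
Conditions: MeMgBr, THF, 0 °C
Reagents that add atoms: methylmagnesium bromide, C[Mg]Br
Why: Grignard 1,2-addition to the aldehyde is fast at 0 °C and leaves the furyl bromide untouched; the racemic carbinol centre is removed in step 2.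

**Step 2**
Reactants: 2 rac-1-(4-bromofuran-2-yl)ethan-1-ol
Product: 3 1-(4-bromofuran-2-yl)ethan-1-one
Conditions: MnO2, CH2Cl2, 25 °C
Reagents that add atoms: none
Why: Activated MnO2 oxidises the furfuryl-type secondary alcohol to the ketone under neutral conditions that spare the furan ring and the C–Br bond.

**Step 3**
Reactants: 3 1-(4-bromofuran-2-yl)ethan-1-one
Product: 4 4-bromo-2-(prop-1-en-2-yl)furan
Conditions: Ph3PCH3Br, KOtBu, THF, 0 → 25 °C
Reagents that add atoms: methyltriphenylphosphonium bromide, C[P+](c1ccccc1)(c1ccccc1)c1ccccc1.[Br-]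
Why: Wittig methylenation of the aryl methyl ketone gives the 1,1-disubstituted alkene under basic conditions, avoiding the acid to which 2-alkenylfurans are sensitive.

**Step 4**
Reactants: 4 4-bromo-2-(prop-1-en-2-yl)furan
Product: 5 (S)-2-[2-(4-bromofuran-2-yl)propyl]-4,4,5,5-tetramethyl-1,3,2-dioxaborolane
Conditions: CuCl (5 mol %), DTBM-SEGPHOS (6 mol %, antipode per the remark), NaOtBu (10 mol %), B2pin2, MeOH, THF, 25 °C
Reagents that add atoms: bis(pinacolato)diboron, CC1(C)OB(OC1(C)C)B1OC(C)(C)C(C)(C)O1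
Why: Copper-catalysed enantioselective protoboration of a 1,1-disubstituted heteroaryl alkene: the ligated Cu–Bpin species adds syn with boron on the terminal carbon, the chiral bisphosphine selects the alkene face, and stereoretentive protonation of the furfurylic C–Cu bond by MeOH fixes the S centre at C4, while the catalytic alkoxide loading should not sustain borylation of the C–Br bond.

**Step 5**
Reactants: 6 7-methoxy-2,2-dimethyl-2H-chromene
Product: 7 7-methoxy-2,2-dimethyl-2H-chromene-6-carbaldehyde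
Conditions: POCl3, DMF, 0 → 25 °C; then aq. NaOAc
Reagents that add atoms: N,N-dimethylformamide, CN(C)C=O; water, O
Why: Vilsmeier–Haack formylation should go to C6, para to the ring oxygen and ortho to the methoxy group, because C8 between the two oxygens is hindered, and the non-protic chloroiminium electrophile spares the acid-sensitive chromene alkene.

**Step 6**
Reactants: 7 7-methoxy-2,2-dimethyl-2H-chromene-6-carbaldehyde
Product: 8 rac-1-(7-methoxy-2,2-dimethyl-2H-chromen-6-yl)ethan-1-ol
Conditions: MeMgBr, THF, 0 °C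
Reagents that add atoms: methylmagnesium bromide, C[Mg]Br
Why: Grignard addition to the aryl aldehyde installs the methyl group; the racemic centre is erased in step 7.

**Step 7**
Reactants: 8 rac-1-(7-methoxy-2,2-dimethyl-2H-chromen-6-yl)ethan-1-ol
Product: 9 1-(7-methoxy-2,2-dimethyl-2H-chromen-6-yl)ethan-1-one
Conditions: MnO2, CH2Cl2, 25 °C
Reagents that add atoms: none
Why: MnO2 oxidises the electron-rich benzylic alcohol to the aryl methyl ketone without touching the chromene alkene.

**Step 8**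
Reactants: 9 1-(7-methoxy-2,2-dimethyl-2H-chromen-6-yl)ethan-1-one
Product: 10 (S)-1-(7-methoxy-2,2-dimethyl-2H-chromen-6-yl)ethan-1-ol
Conditions: RuCl2[(R)-xylbinap][(R)-daipen] (0.2 mol %), KOtBu (2 mol %), H2 (8 atm), iPrOH, 25 °C
Reagents that add atoms: none
Why: Noyori asymmetric hydrogenation with the diphosphine/diamine RuCl2 catalyst reduces C=O by outer-sphere hydride/proton transfer and leaves C=C alone; the (R)-diphosphine/(R)-diamine pair should deliver hydride to the face that gives the S alcohol, as it does for acetophenone.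

**Step 9**
Reactants: 10 (S)-1-(7-methoxy-2,2-dimethyl-2H-chromen-6-yl)ethan-1-ol
Product: 11 (S)-1-(7-methoxy-2,2-dimethyl-2H-chromen-6-yl)ethyl N,N-diisopropylcarbamate
Conditions: NaH, iPr2NCOCl, THF, 0 → 50 °C
Reagents that add atoms: N,N-diisopropylcarbamoyl chloride, CC(C)N(C(C)C)C(Cl)=O
Why: O-Carbamoylation of the sodium alkoxide breaks no bond at the stereocentre and avoids acid that could ionise the electron-rich benzylic C–O bond.

**Step 10**
Reactants: 11 (S)-1-(7-methoxy-2,2-dimethyl-2H-chromen-6-yl)ethyl N,N-diisopropylcarbamate; 5 (S)-2-[2-(4-bromofuran-2-yl)propyl]-4,4,5,5-tetramethyl-1,3,2-dioxaborolane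
Product: 15 (2R,4S)-4-(4-bromofuran-2-yl)-2-(7-methoxy-2,2-dimethyl-2H-chromen-6-yl)pentan-2-ol, via lithiated carbamate 12 (not isolated), via lithium boronate complex 13 (not isolated), via tertiary boronic ester 14 (not isolated)
Conditions: 11 (1.3 equiv), sBuLi (1.2 equiv), Et2O, −78 °C; 5 (1.0 equiv), −78 → 25 °C; then NaOH, H2O2, THF/H2O, 0 °C
Reagents that add atoms: hydrogen peroxide, OO
Why: Lithiation–borylation (1,2-metallate rearrangement): carbamate-directed benzylic deprotonation and trapping by the pinacol boronic ester both go with retention, the 1,2-shift of the primary alkyl group expels the carbamate with inversion and C–B oxidation goes with retention, so the S carbamate and the S boronic ester should give the (2R,4S) alcohol; 5 meets only the preformed lithiated carbamate (sBuLi is limiting), so the furyl bromide should not be exchanged.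

**Step 11**
Reactants: 15 (2R,4S)-4-(4-bromofuran-2-yl)-2-(7-methoxy-2,2-dimethyl-2H-chromen-6-yl)pentan-2-ol
Product: 16 {[(2R,4S)-4-(4-bromofuran-2-yl)-2-(7-methoxy-2,2-dimethyl-2H-chromen-6-yl)pentan-2-yl]oxy}triethylsilane
Conditions: TESOTf, 2,6-lutidine, CH2Cl2, −78 → 0 °C
Reagents that add atoms: triethylsilyl trifluoromethanesulfonate, CC[Si](CC)(CC)OS(=O)(=O)C(F)(F)F
Why: Silyl triflate with 2,6-lutidine is the standard way to cap a hindered tertiary alcohol, and the base keeps the medium non-acidic so that the electron-rich benzylic centre does not ionise.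

**Step 12**
Reactants: 16 {[(2R,4S)-4-(4-bromofuran-2-yl)-2-(7-methoxy-2,2-dimethyl-2H-chromen-6-yl)pentan-2-yl]oxy}triethylsilane
Product: 18 5-[(2S,4R)-4-(7-methoxy-2,2-dimethyl-2H-chromen-6-yl)-4-(triethylsilyloxy)pentan-2-yl]furan-3-carbaldehyde, via furyllithium 17 (not isolated)
Conditions: nBuLi, THF, −78 °C; DMF, −78 → 0 °C
Reagents that add atoms: N,N-dimethylformamide, CN(C)C=O
Why: Bromine–lithium exchange at −78 °C is faster than deprotonation or isomerisation to the 5-lithio species, and the furyllithium is formylated by DMF (Bouveault reaction) with the silyl ether, the chromene and both stereocentres untouched.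

**Step 13**
Reactants: 18 5-[(2S,4R)-4-(7-methoxy-2,2-dimethyl-2H-chromen-6-yl)-4-(triethylsilyloxy)pentan-2-yl]furan-3-carbaldehyde; 19 pentane-2,4-dione
Product: 20 3-({5-[(2S,4R)-4-(7-methoxy-2,2-dimethyl-2H-chromen-6-yl)-4-(triethylsilyloxy)pentan-2-yl]furan-3-yl}methylidene)pentane-2,4-dione
Conditions: piperidine (20 mol %), AcOH (20 mol %), 4 Å MS, toluene, 25–40 °C
Reagents that add atoms: none
Why: Knoevenagel condensation under piperidinium acetate catalysis joins the aldehyde carbon (future C4') to the central carbon of the dione (future C5'); the diketone is symmetric, so the new alkene has no geometry.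

**Step 14**
Reactants: 20 3-({5-[(2S,4R)-4-(7-methoxy-2,2-dimethyl-2H-chromen-6-yl)-4-(triethylsilyloxy)pentan-2-yl]furan-3-yl}methylidene)pentane-2,4-dione
Product: 21 (E)-4-(tert-butyldimethylsilyloxy)-3-({5-[(2S,4R)-4-(7-methoxy-2,2-dimethyl-2H-chromen-6-yl)-4-(triethylsilyloxy)pentan-2-yl]furan-3-yl}methylidene)pent-4-en-2-one
Conditions: TBSOTf (1.2 equiv), Et3N, CH2Cl2, −78 → 0 °C; used crude after filtration through Et3N-deactivated silica
Reagents that add atoms: tert-butyldimethylsilyl trifluoromethanesulfonate, CC(C)(C)[Si](C)(C)OS(=O)(=O)C(F)(F)F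
Why: Soft enolisation (silyl triflate/amine) gives the 2-silyloxydiene; the acetyl group cis to the furan is twisted out of conjugation and is the more ketone-like, whereas the trans acetyl stays in the furan–alkene–carbonyl push–pull system, so silylation of the cis acetyl, which keeps that conjugation and gives the E isomer, should be preferred.

**Step 15**
Reactants: 21 (E)-4-(tert-butyldimethylsilyloxy)-3-({5-[(2S,4R)-4-(7-methoxy-2,2-dimethyl-2H-chromen-6-yl)-4-(triethylsilyloxy)pentan-2-yl]furan-3-yl}methylidene)pent-4-en-2-one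
Product: 23 1-{6-(tert-butyldimethylsilyloxy)-2-[(2S,4R)-4-(7-methoxy-2,2-dimethyl-2H-chromen-6-yl)-4-(triethylsilyloxy)pentan-2-yl]-1-benzofuran-5-yl}ethan-1-one, via dihydrobenzofuran 22 (not isolated)
Conditions: toluene (0.01 M), NaHCO3, 110 °C; DDQ (1.2 equiv) added in portions, same flask
Reagents that add atoms: none
Why: Proposed new method: heating should let the E-configured silyloxytriene (enol-ether C=CH2, C4'=C5', furan C4=C5) close by a thermal disrotatory 6π-electrocyclisation in which the nucleophilic enol-ether CH2 (C7') bonds to furan C5 (C7a'), a carbon made electrophilic by the O1–C5=C4–CH=C–C=O push–pull path to the acetyl group, giving dihydrobenzofuran 22. The closest known chemistry is the thermal 6π-electrocyclisation–dehydrogenation of dienyl-substituted heteroarenes (3-dienylindoles to carbazoles); furan is less aromatic than indole or benzene and should give up its C4=C5 bond more readily. The six-membered carbocycle closes in the electrocyclic mode (formally 6-endo at both termini); the only new stereocentre, C7a' of 22, is transient and is erased when DDQ abstracts hydride from C7a' (allylic and α to oxygen) and C7' loses a proton, an irreversible aromatisation that drains the otherwise unfavourable pericyclic equilibrium. The step needs closure at furan C5 and not C3, which the bond localisation of furan secures (the side chain sits on C4, whose only ring double bond is to C5, and bonding at C3 would require a non-Kekulé species), and it needs the E geometry set in step 14. DDQ should spare the chromene (2H-chromenes are themselves prepared with DDQ), NaHCO3 keeps DDQH2 from ionising the tertiary benzylic silyl ether, and high dilution disfavours Diels–Alder dimerisation of the silyloxydiene.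

**Step 16**
Reactants: 23 1-{6-(tert-butyldimethylsilyloxy)-2-[(2S,4R)-4-(7-methoxy-2,2-dimethyl-2H-chromen-6-yl)-4-(triethylsilyloxy)pentan-2-yl]-1-benzofuran-5-yl}ethan-1-one
Product: 24 1-{6-hydroxy-2-[(2S,4R)-4-hydroxy-4-(7-methoxy-2,2-dimethyl-2H-chromen-6-yl)pentan-2-yl]-1-benzofuran-5-yl}ethan-1-one
Conditions: TBAF, AcOH, THF, 0 → 25 °C
Reagents that add atoms: none
Why: Fluoride-mediated desilylation cleaves the aryl silyl ether and the tertiary triethylsilyl ether, and acetic acid tempers the basicity of the phenoxide and alkoxide without being strong enough to ionise the tertiary benzylic alcohol.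

**Compound list**
1 | 4-bromofuran-2-carbaldehyde | O=Cc1cc(Br)co1 | starting material
2 | rac-1-(4-bromofuran-2-yl)ethan-1-ol | CC(O)c1cc(Br)co1 | intermediate
3 | 1-(4-bromofuran-2-yl)ethan-1-one | CC(=O)c1cc(Br)co1 | intermediate
4 | 4-bromo-2-(prop-1-en-2-yl)furan | C=C(C)c1cc(Br)co1 | intermediate
5 | (S)-2-[2-(4-bromofuran-2-yl)propyl]-4,4,5,5-tetramethyl-1,3,2-dioxaborolane | CC1(C)OB(C[C@H](C)c2cc(Br)co2)OC1(C)C | intermediate
6 | 7-methoxy-2,2-dimethyl-2H-chromene | COc1ccc2C=CC(C)(C)Oc2c1 | starting material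
7 | 7-methoxy-2,2-dimethyl-2H-chromene-6-carbaldehyde | COc1cc2c(cc1C=O)C=CC(C)(C)O2 | intermediate
8 | rac-1-(7-methoxy-2,2-dimethyl-2H-chromen-6-yl)ethan-1-ol | COc1cc2c(cc1C(C)O)C=CC(C)(C)O2 | intermediate
9 | 1-(7-methoxy-2,2-dimethyl-2H-chromen-6-yl)ethan-1-one | COc1cc2c(cc1C(C)=O)C=CC(C)(C)O2 | intermediate
10 | (S)-1-(7-methoxy-2,2-dimethyl-2H-chromen-6-yl)ethan-1-ol | COc1cc2c(cc1[C@H](C)O)C=CC(C)(C)O2 | intermediate
11 | (S)-1-(7-methoxy-2,2-dimethyl-2H-chromen-6-yl)ethyl N,N-diisopropylcarbamate | COc1cc2c(cc1[C@H](C)OC(=O)N(C(C)C)C(C)C)C=CC(C)(C)O2 | intermediate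
12 | lithiated carbamate (11 with the benzylic H replaced by Li, configuration retained) | COc1cc2c(cc1[C@]([Li])(C)OC(=O)N(C(C)C)C(C)C)C=CC(C)(C)O2 | intermediate
13 | lithium boronate complex (boron carries the carbamoyloxy-substituted benzylic carbon of 12, the (S)-2-(4-bromofuran-2-yl)propyl group and pinacol) | COc1cc2c(cc1[C@](C)(OC(=O)N(C(C)C)C(C)C)[B-]1(C[C@H](C)c3cc(Br)co3)OC(C)(C)C(C)(C)O1)C=CC(C)(C)O2.[Li+] | intermediate
14 | 2-[(2S,4S)-4-(4-bromofuran-2-yl)-2-(7-methoxy-2,2-dimethyl-2H-chromen-6-yl)pentan-2-yl]-4,4,5,5-tetramethyl-1,3,2-dioxaborolane | COc1cc2c(cc1[C@](C)(B1OC(C)(C)C(C)(C)O1)C[C@H](C)c1cc(Br)co1)C=CC(C)(C)O2 | intermediate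
15 | (2R,4S)-4-(4-bromofuran-2-yl)-2-(7-methoxy-2,2-dimethyl-2H-chromen-6-yl)pentan-2-ol | COc1cc2c(cc1[C@](C)(O)C[C@H](C)c1cc(Br)co1)C=CC(C)(C)O2 | intermediate
16 | {[(2R,4S)-4-(4-bromofuran-2-yl)-2-(7-methoxy-2,2-dimethyl-2H-chromen-6-yl)pentan-2-yl]oxy}triethylsilane | COc1cc2c(cc1[C@](C)(O[Si](CC)(CC)CC)C[C@H](C)c1cc(Br)co1)C=CC(C)(C)O2 | intermediate
17 | furyllithium (16 with Br replaced by Li) | COc1cc2c(cc1[C@](C)(O[Si](CC)(CC)CC)C[C@H](C)c1cc([Li])co1)C=CC(C)(C)O2 | intermediate
18 | 5-[(2S,4R)-4-(7-methoxy-2,2-dimethyl-2H-chromen-6-yl)-4-(triethylsilyloxy)pentan-2-yl]furan-3-carbaldehyde | COc1cc2c(cc1[C@](C)(O[Si](CC)(CC)CC)C[C@H](C)c1cc(C=O)co1)C=CC(C)(C)O2 | intermediate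
19 | pentane-2,4-dione | CC(=O)CC(C)=O | starting material
20 | 3-({5-[(2S,4R)-4-(7-methoxy-2,2-dimethyl-2H-chromen-6-yl)-4-(triethylsilyloxy)pentan-2-yl]furan-3-yl}methylidene)pentane-2,4-dione | COc1cc2c(cc1[C@](C)(O[Si](CC)(CC)CC)C[C@H](C)c1cc(C=C(C(C)=O)C(C)=O)co1)C=CC(C)(C)O2 | intermediate
21 | (E)-4-(tert-butyldimethylsilyloxy)-3-({5-[(2S,4R)-4-(7-methoxy-2,2-dimethyl-2H-chromen-6-yl)-4-(triethylsilyloxy)pentan-2-yl]furan-3-yl}methylidene)pent-4-en-2-one | COc1cc2c(cc1[C@](C)(O[Si](CC)(CC)CC)C[C@H](C)c1cc(/C=C(/C(C)=O)C(=C)O[Si](C)(C)C(C)(C)C)co1)C=CC(C)(C)O2 | intermediate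
22 | 1-{6-(tert-butyldimethylsilyloxy)-2-[(2S,4R)-4-(7-methoxy-2,2-dimethyl-2H-chromen-6-yl)-4-(triethylsilyloxy)pentan-2-yl]-7,7a-dihydro-1-benzofuran-5-yl}ethan-1-one (both C7a epimers) | COc1cc2c(cc1[C@](C)(O[Si](CC)(CC)CC)C[C@H](C)C1=CC3=CC(C(C)=O)=C(O[Si](C)(C)C(C)(C)C)CC3O1)C=CC(C)(C)O2 | intermediate
23 | 1-{6-(tert-butyldimethylsilyloxy)-2-[(2S,4R)-4-(7-methoxy-2,2-dimethyl-2H-chromen-6-yl)-4-(triethylsilyloxy)pentan-2-yl]-1-benzofuran-5-yl}ethan-1-one | COc1cc2c(cc1[C@](C)(O[Si](CC)(CC)CC)C[C@H](C)c1cc3cc(C(C)=O)c(O[Si](C)(C)C(C)(C)C)cc3o1)C=CC(C)(C)O2 | intermediate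
24 | 1-{6-hydroxy-2-[(2S,4R)-4-hydroxy-4-(7-methoxy-2,2-dimethyl-2H-chromen-6-yl)pentan-2-yl]-1-benzofuran-5-yl}ethan-1-one | COc1cc2c(cc1[C@](C)(O)C[C@H](C)c1cc3cc(C(C)=O)c(O)cc3o1)C=CC(C)(C)O2 | target

**Step count**
Total: 16 steps. Longest linear sequence: 12 steps (6 → 24, steps 5–16).

**Steps most likely to fail**

1. Step 15 (proposed new method). The ring closure may stay on the open side of the equilibrium, the diene may dimerise by Diels–Alder reaction, or DDQ may attack the enol ether before closure.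
Fallback (known chemistry; sets out from 11, rejoins at 24): the benzofuran is assembled by alkyne/ortho-iodophenol annulation instead of by building onto a furan. Commercial (R)-3-bromo-2-methylpropan-1-ol is silylated (TBSCl, imidazole) to (R)-(3-bromo-2-methylpropoxy)(tert-butyl)dimethylsilane F1. This is borylated (B2pin2, CuI, PPh3, LiOMe, DMF) to (S)-tert-butyldimethyl[2-methyl-3-(4,4,5,5-tetramethyl-1,3,2-dioxaborolan-2-yl)propoxy]silane F2. Lithiation–borylation of 11 with F2 under the conditions of step 10 should give tert-butyl{[(2S,4S)-4-(7-methoxy-2,2-dimethyl-2H-chromen-6-yl)-2-methyl-4-(4,4,5,5-tetramethyl-1,3,2-dioxaborolan-2-yl)pentyl]oxy}dimethylsilane F3. NaOH/H2O2 then gives (2R,4S)-5-(tert-butyldimethylsilyloxy)-2-(7-methoxy-2,2-dimethyl-2H-chromen-6-yl)-4-methylpentan-2-ol F4. TBAF frees (2S,4R)-4-(7-methoxy-2,2-dimethyl-2H-chromen-6-yl)-2-methylpentane-1,4-diol F5. Oxidation of the primary alcohol with one equivalent of Dess–Martin periodinane gives (3S,5R)-5-(7-methoxy-2,2-dimethyl-2H-chromen-6-yl)-3,5-dimethyloxolan-2-ol F6 (lactol). The Ohira–Bestmann reagent (K2CO3, MeOH) converts it into (2R,4S)-2-(7-methoxy-2,2-dimethyl-2H-chromen-6-yl)-4-methylhex-5-yn-2-ol F7. Sonogashira coupling of F7 with 1-(2,4-dihydroxy-5-iodophenyl)ethan-1-one F8 (from 2,4-dihydroxyacetophenone and ICl in AcOH), with in-flask 5-endo cyclisation of the ortho hydroxyl onto the alkyne (PdCl2(PPh3)2, CuI, Et3N, DMF, 60 °C), should give 24 directly.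

2. Step 14. Silylation may fall on the acetyl group trans to the furan, giving the Z dienol ether that cannot cyclise, or the dienol ether may hydrolyse on handling.
Fallback (sets out from 20, rejoins at 24): both acetyl groups are enol-silylated (TBSOTf 3 equiv, Et3N, CH2Cl2, 0 → 25 °C) to the symmetric 3-({5-[(2S,4R)-4-(7-methoxy-2,2-dimethyl-2H-chromen-6-yl)-4-(triethylsilyloxy)pentan-2-yl]furan-3-yl}methylidene)-2,4-bis(tert-butyldimethylsilyloxy)penta-1,4-diene F9, which always has a silyloxyvinyl group cis to the furan. Heating as in step 15, with activated MnO2 in place of DDQ because an enol ether remains in the product, should give tert-butyl{[5-[1-(tert-butyldimethylsilyloxy)ethenyl]-2-[(2S,4R)-4-(7-methoxy-2,2-dimethyl-2H-chromen-6-yl)-4-(triethylsilyloxy)pentan-2-yl]-1-benzofuran-6-yl]oxy}dimethylsilane F10. TBAF/AcOH then cleaves the aryl silyl ether, the enol ether (to the acetyl group) and the triethylsilyl ether to give 24.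

3. Step 4. Facial selectivity may be poor with the furyl-substituted alkene, or the C–Br bond may be borylated in competition.
Fallback (sets out from 3, rejoins at 5): boron–Wittig olefination of 3 with CH2(Bpin)2 and LiTMP (THF, −78 → 25 °C) gives (E)-2-[2-(4-bromofuran-2-yl)prop-1-en-1-yl]-4,4,5,5-tetramethyl-1,3,2-dioxaborolane F11. Asymmetric hydrogenation of this alkenyl boronate (H2, [Ir(cod)(L)]BArF with L a chiral phosphine–oxazoline, CH2Cl2) sets C4 by hydrogen delivery instead of by boron addition and should give 5.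

**Further compounds**
F1 | step 15 | (R)-(3-bromo-2-methylpropoxy)(tert-butyl)dimethylsilane | CC(C)(C)[Si](C)(C)OC[C@@H](C)CBr
F2 | step 15 | (S)-tert-butyldimethyl[2-methyl-3-(4,4,5,5-tetramethyl-1,3,2-dioxaborolan-2-yl)propoxy]silane | CC(C)(C)[Si](C)(C)OC[C@@H](C)CB1OC(C)(C)C(C)(C)O1
F3 | step 15 | tert-butyl{[(2S,4S)-4-(7-methoxy-2,2-dimethyl-2H-chromen-6-yl)-2-methyl-4-(4,4,5,5-tetramethyl-1,3,2-dioxaborolan-2-yl)pentyl]oxy}dimethylsilane | COc1cc2c(cc1[C@](C)(B1OC(C)(C)C(C)(C)O1)C[C@H](C)CO[Si](C)(C)C(C)(C)C)C=CC(C)(C)O2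
F4 | step 15 | (2R,4S)-5-(tert-butyldimethylsilyloxy)-2-(7-methoxy-2,2-dimethyl-2H-chromen-6-yl)-4-methylpentan-2-ol | COc1cc2c(cc1[C@](C)(O)C[C@H](C)CO[Si](C)(C)C(C)(C)C)C=CC(C)(C)O2
F5 | step 15 | (2S,4R)-4-(7-methoxy-2,2-dimethyl-2H-chromen-6-yl)-2-methylpentane-1,4-diol | COc1cc2c(cc1[C@](C)(O)C[C@H](C)CO)C=CC(C)(C)O2
F6 | step 15 | (3S,5R)-5-(7-methoxy-2,2-dimethyl-2H-chromen-6-yl)-3,5-dimethyloxolan-2-ol | COc1cc2c(cc1[C@@]1(C)C[C@H](C)C(O)O1)C=CC(C)(C)O2
F7 | step 15 | (2R,4S)-2-(7-methoxy-2,2-dimethyl-2H-chromen-6-yl)-4-methylhex-5-yn-2-ol | COc1cc2c(cc1[C@](C)(O)C[C@H](C)C#C)C=CC(C)(C)O2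
F8 | step 15 | 1-(2,4-dihydroxy-5-iodophenyl)ethan-1-one | CC(=O)c1cc(I)c(O)cc1O
F9 | step 14 | 3-({5-[(2S,4R)-4-(7-methoxy-2,2-dimethyl-2H-chromen-6-yl)-4-(triethylsilyloxy)pentan-2-yl]furan-3-yl}methylidene)-2,4-bis(tert-butyldimethylsilyloxy)penta-1,4-diene | COc1cc2c(cc1[C@](C)(O[Si](CC)(CC)CC)C[C@H](C)c1cc(C=C(C(=C)O[Si](C)(C)C(C)(C)C)C(=C)O[Si](C)(C)C(C)(C)C)co1)C=CC(C)(C)O2
F10 | step 14 | tert-butyl{[5-[1-(tert-butyldimethylsilyloxy)ethenyl]-2-[(2S,4R)-4-(7-methoxy-2,2-dimethyl-2H-chromen-6-yl)-4-(triethylsilyloxy)pentan-2-yl]-1-benzofuran-6-yl]oxy}dimethylsilane | COc1cc2c(cc1[C@](C)(O[Si](CC)(CC)CC)C[C@H](C)c1cc3cc(C(=C)O[Si](C)(C)C(C)(C)C)c(O[Si](C)(C)C(C)(C)C)cc3o1)C=CC(C)(C)O2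
F11 | step 4 | (E)-2-[2-(4-bromofuran-2-yl)prop-1-en-1-yl]-4,4,5,5-tetramethyl-1,3,2-dioxaborolane | C/C(=C\B1OC(C)(C)C(C)(C)O1)c1cc(Br)co1
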